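**Plan**

- Retrosynthesis: the C1 acyloxy acetal is cut back to a lactone and the C7 ester to an alcohol. The C6–C7 and C9–C8 bonds are then cut together, leaving a flat 5-(acetoxymethyl)-4-methyl-2-pyranone and the ketoaldehyde OHC–CO–CH2O-isovaleryl.
- Enabling feature: at the 2-pyranone oxidation level of the pyran ring (O2, C1, C9, C5, C4, C3), C6 (the methyl carbon on C5) and C9 are the gamma and alpha carbons of one vinylogous enolate. C7 and C8 both carry oxygen, so the cyclopentene ring is a [3+2] union of this 1,3-bis-nucleophile with a 1,2-dicarbonyl.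
- Forward: the pyranone ring is made first from dimethyl 3-methylglutaconate. The cyclopentene ring follows in one flask (vinylogous Mukaiyama aldol for C6–C7, then Mukaiyama aldol for C9–C8). C7 is then oxidised and reduced, esterified, and the C1 acyloxy acetal is made last.
- Stereochemistry: a chiral copper bis(oxazoline) Lewis acid sets C7, which relays to C8 and C9 in the ring closure. C7 is then reset trans to O8 by hydride delivery from the C8 hydroxyl, C1 by axial hydride addition to the lactone, and the side-chain centre comes from (S)-3-methylpentanoic acid.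

Key step: step 7

Assumption: iridoid numbering is used throughout (O2; C1 acetal carbon; C3=C4; C5=C6; C7; C8; C9; C10 = CH2O on C8; C11 = CH2O on C4). Compounds 1, 8 (sold as its dimer, drawn as the monomer), 9, 17, 19 and both enantiomers of t-Bu-box, 2,2'-(propane-2,2-diyl)bis(4-tert-butyl-4,5-dihydro-1,3-oxazole), are taken as commercial.

**Step 1**
Reactants: 1 dimethyl 3-methylpent-2-enedioate (dimethyl 3-methylglutaconate, E/Z mixture)
Product: 4 4-methyl-2-oxo-2H-pyran-5-carboxylic acid, via enaminodiester 2 (not isolated), via pyranone methyl ester 3 (not isolated)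
Conditions: Me2NCH(OMe)2, toluene, 100 °C; then 6 M HCl, AcOH, 90 °C
Reagents that add atoms: N,N-dimethylformamide dimethyl acetal COC(OC)N(C)C; water O
Why: The doubly activated C4 methylene condenses with the amide acetal, aqueous acid turns the enamine into an enol that lactonises onto the other ester (coumalate-type 2-pyranone synthesis), and the remaining ester is hydrolysed under the same conditions.

**Step 2**
Reactants: 4 4-methyl-2-oxo-2H-pyran-5-carboxylic acid
Product: 5 5-(hydroxymethyl)-4-methyl-2H-pyran-2-one
Conditions: BH3·SMe2, THF, 0 to 23 °C; MeOH quench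
Reagents that add atoms: none
Why: Borane reduces a carboxylic acid through its acyloxyborane much faster than it attacks a lactone, so the pyranone should survive (chemoselective borane reduction).

**Step 3**
Reactants: 5 5-(hydroxymethyl)-4-methyl-2H-pyran-2-one
Product: 6 (4-methyl-2-oxo-2H-pyran-5-yl)methyl acetate
Conditions: Ac2O, pyridine, DMAP (cat.), CH2Cl2, 0 °C
Reagents that add atoms: acetic anhydride CC(=O)OC(C)=O
Why: Routine acetylation of a primary alcohol; this installs the C11 acetate of the target at the outset.

**Step 4**
Reactants: 6 (4-methyl-2-oxo-2H-pyran-5-yl)methyl acetate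
Product: 7 [4-methylidene-6-(trimethylsilyloxy)-4H-pyran-3-yl]methyl acetate
Conditions: TMSOTf, Et3N, Et2O, 0 °C; filtered under argon, used crude
Reagents that add atoms: trimethylsilyl trifluoromethanesulfonate C[Si](C)(C)OS(=O)(=O)C(F)(F)F
Why: O-Silylation of the basic pyranone carbonyl gives an aromatic 2-silyloxypyrylium ion whose 4-methyl group is acidic enough for triethylamine, which should give the silyl dienol ether (soft enolisation).

**Step 5**
Reactants: 8 1,3-dihydroxyacetone (in excess); 9 3-methylbutanoyl chloride
Product: 10 3-hydroxy-2-oxopropyl 3-methylbutanoate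
Conditions: pyridine, CH2Cl2, 0 °C
Reagents that add atoms: none
Why: Acylation of one of two equivalent primary hydroxyls with the diol in excess should favour the monoester, and the surplus diol is removed by aqueous washing (esterification with an acid chloride).

**Step 6**
Reactants: 10 3-hydroxy-2-oxopropyl 3-methylbutanoate
Product: 11 2,3-dioxopropyl 3-methylbutanoate
Conditions: IBX, EtOAc, 75 °C; filtration, short-path distillation, used fresh
Reagents that add atoms: none
Why: IBX oxidation of a primary alpha-ketol to the alpha-ketoaldehyde under water-free conditions, so the aldehyde is obtained as the anhydrous monomer needed for Lewis acid catalysis.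

**Step 7**
Reactants: 7 [4-methylidene-6-(trimethylsilyloxy)-4H-pyran-3-yl]methyl acetate; 11 2,3-dioxopropyl 3-methylbutanoate
Product: 14 (7R,8R,9S)-7,8-cis-diol lactone, via silyl aldol adduct 12 (not isolated), via bis(trimethylsilyl) ether 13 (not isolated)
Conditions: [Cu((R,R)-t-Bu-box)](SbF6)2 (10 mol %), CH2Cl2, −78 °C; then i-Pr2NEt, TMSOTf, −78 to −40 °C; then 1 M HCl, THF, 0 °C
Reagents that add atoms: none
Why: Proposed new method: the silyl dienol ether adds through its exocyclic carbon C6 to the aldehyde of 11, which is held as a five-membered chelate with the ketone oxygen on the chiral divalent copper Lewis acid (vinylogous Mukaiyama aldol; closest known type is the copper bis(oxazoline)-catalysed addition of silyl ketene acetals and dienolates to glyoxylates, pyruvates and alkoxyacetaldehydes), and this restores the aromatic pyranone and should set C7 (R) by attack on the re face, the sense being assigned by analogy and the antipodal ligand being equally available. TMSOTf then O-silylates the pyranone carbonyl to a 2-silyloxypyrylium ion, the amine removes a C6 proton, and the regenerated dienol ether, now able to react only at C9, closes onto the silyl-activated C8 ketone in a 5-(enolexo)-exo-trig intramolecular Mukaiyama aldol (closest known type: one-pot enol silane formation and Mukaiyama aldol with a silyl triflate and an amine). C8 and C9 are set in this closure relative to C7: the C7–OSi bond is expected to lie antiperiplanar to the forming C9–C8 bond, the ketone oxygen to sit inside over the pyran ring and the CH2O-acyl arm outside next to H9, which gives the 7,8-cis diol with O8 cis to C1. The selectivities needed are aldehyde over ketone (intrinsic electrophilicity), gamma over alpha attack in the first bond (rearomatisation), enolisation of the pyranone and not of the ketone (only the pyranone gives an aromatic O-silyl cation), and survival of the allylic acetate (excess amine, low temperature). Dilute acid on work-up cleaves both trimethylsilyl ethers.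

**Step 8**
Reactants: 14 (7R,8R,9S)-7,8-cis-diol lactone
Product: 15 (8R,9S)-8-hydroxy-7-oxo lactone (enone)
Conditions: IBX, DMSO, 23 °C
Reagents that add atoms: none
Why: IBX oxidises the secondary allylic alcohol to the enone, leaves the tertiary alcohol alone and does not cleave the glycol; C7 has served as the relay and is erased here.

**Step 9**
Reactants: 15 (8R,9S)-8-hydroxy-7-oxo lactone
Product: 16 (7S,8R,9S)-7,8-trans-diol lactone
Conditions: Me4NBH(OAc)3, MeCN/AcOH, −25 °C
Reagents that add atoms: none
Why: The tertiary C8 hydroxyl exchanges onto boron and delivers hydride to the neighbouring ketone on its own face, so the new C7 hydroxyl should form trans to O8 and cis to C10, while esters and the lactone are inert to this reagent (hydroxyl-directed Evans–Saksena reduction).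

**Step 10**
Reactants: 16 (7S,8R,9S)-7,8-trans-diol lactone; 17 (S)-3-methylpentanoic acid
Product: 18 (7S,8R,9S)-7-O-[(S)-3-methylpentanoyl] lactone
Conditions: DCC, DMAP (cat.), CH2Cl2, 0 to 23 °C
Reagents that add atoms: none
Why: Steglich esterification should acylate the secondary allylic hydroxyl and leave the hindered tertiary C8 hydroxyl free; no stereocentre is touched.

**Step 11**
Reactants: 18 (7S,8R,9S)-7-O-[(S)-3-methylpentanoyl] lactone; 19 3-methylbut-2-enoyl chloride
Product: 21 target CNP0297662.1, via hemiacetal aluminate 20 (not isolated)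
Conditions: LiAlH(OtBu)3, THF, −40 to −10 °C; then pyridine, DMAP, 19, −40 to 0 °C
Reagents that add atoms: none
Why: The hindered hydride reduces the activated enol-lactone carbonyl but not alkyl esters, adding axially on the face anti to H9 and C10 (the face of the C8 hydroxyl), and the aluminium hemiacetal is acylated in the flask with retention to give the equatorial 1-acyloxy group with C1 (S) (reductive acylation of a lactone).

**Compound list**

1 | dimethyl 3-methylpent-2-enedioate (E/Z mixture) | COC(=O)CC(C)=CC(=O)OC | starting material
2 | dimethyl 2-[(dimethylamino)methylidene]-3-methylpent-3-enedioate | COC(=O)C(=CN(C)C)C(C)=CC(=O)OC | intermediate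
3 | methyl 4-methyl-2-oxo-2H-pyran-5-carboxylate | COC(=O)C1=COC(=O)C=C1C | intermediate
4 | 4-methyl-2-oxo-2H-pyran-5-carboxylic acid | OC(=O)C1=COC(=O)C=C1C | intermediate
5 | 5-(hydroxymethyl)-4-methyl-2H-pyran-2-one | CC1=CC(=O)OC=C1CO | intermediate
6 | (4-methyl-2-oxo-2H-pyran-5-yl)methyl acetate | CC1=CC(=O)OC=C1COC(C)=O | intermediate
7 | [4-methylidene-6-(trimethylsilyloxy)-4H-pyran-3-yl]methyl acetate | C=C1C=C(O[Si](C)(C)C)OC=C1COC(C)=O | intermediate
8 | 1,3-dihydroxyacetone | OCC(=O)CO | starting material
9 | 3-methylbutanoyl chloride | CC(C)CC(Cl)=O | starting material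
10 | 3-hydroxy-2-oxopropyl 3-methylbutanoate | CC(C)CC(=O)OCC(=O)CO | intermediate
11 | 2,3-dioxopropyl 3-methylbutanoate | CC(C)CC(=O)OCC(=O)C=O | intermediate
12 | (3R)-4-[5-(acetoxymethyl)-2-oxo-2H-pyran-4-yl]-2-oxo-3-(trimethylsilyloxy)butyl 3-methylbutanoate | CC(C)CC(=O)OCC(=O)[C@H](O[Si](C)(C)C)CC1=CC(=O)OC=C1COC(C)=O | intermediate
13 | (7R,8R,9S)-7,8-bis(trimethylsilyloxy) lactone: cyclopenta[c]pyran-1-one with C3=C4 and C5=C6, CH2OAc on C4, CH2O-isovaleryl on C8, both silyloxy groups and C1 on one face | C[Si](C)(C)O[C@@H]1C=C2C(COC(C)=O)=COC(=O)[C@@H]2[C@@]1(O[Si](C)(C)C)COC(=O)CC(C)C | intermediate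
14 | (7R,8R,9S)-7,8-cis-diol lactone: as 13 with free 7-OH and 8-OH (7-OH, 8-OH and C1 on one face; H9 and C10 on the other) | O[C@@H]1C=C2C(COC(C)=O)=COC(=O)[C@@H]2[C@@]1(O)COC(=O)CC(C)C | intermediate
15 | (8R,9S)-8-hydroxy-7-oxo lactone (C5=C6–C7=O enone) | O=C1C=C2C(COC(C)=O)=COC(=O)[C@@H]2[C@@]1(O)COC(=O)CC(C)C | intermediate
16 | (7S,8R,9S)-7,8-trans-diol lactone (7-OH cis to C10 and H9) | O[C@H]1C=C2C(COC(C)=O)=COC(=O)[C@@H]2[C@@]1(O)COC(=O)CC(C)C | intermediate
17 | (S)-3-methylpentanoic acid | CC[C@H](C)CC(=O)O | starting material
18 | (7S,8R,9S)-7-O-[(S)-3-methylpentanoyl]-8-hydroxy lactone | CC[C@H](C)CC(=O)O[C@H]1C=C2C(COC(C)=O)=COC(=O)[C@@H]2[C@@]1(O)COC(=O)CC(C)C | intermediate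
19 | 3-methylbut-2-enoyl chloride | CC(C)=CC(Cl)=O | starting material
20 | lithium tri-tert-butoxyaluminate of the (1S) hemiacetal of 18 | CC[C@H](C)CC(=O)O[C@H]1C=C2C(COC(C)=O)=CO[C@@H](O[Al-](OC(C)(C)C)(OC(C)(C)C)OC(C)(C)C)[C@@H]2[C@@]1(O)COC(=O)CC(C)C.[Li+] | intermediate
21 | CNP0297662.1, (1S,7S,8R,9S): 1-O-(3-methylbut-2-enoyl), 7-O-[(S)-3-methylpentanoyl], 8-hydroxy, 10-O-(3-methylbutanoyl), 11-O-acetyl | CC[C@H](C)CC(=O)O[C@H]1C=C2C(COC(C)=O)=CO[C@@H](OC(=O)C=C(C)C)[C@@H]2[C@@]1(O)COC(=O)CC(C)C | target

**Step count and risks**

Total steps: 11. Longest linear sequence: 9 (steps 1 to 4, then 7 to 11).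

Step 7 (Proposed new method) is the most likely to fail. The ring closure could proceed with poor or reversed diastereocontrol, which would relay the wrong absolute sense from C7 to C8. The amine and silyl triflate could also enolise the ketone instead of the pyranone, or the allylic acetate could ionise from the electron-rich dienol ether. The fallback sets out from 7 and 11 and returns at 14, making each bond separately by established reactions on isolated intermediates. The copper-catalysed vinylogous Mukaiyama aldol is run alone and worked up with dilute acid to the free aldol F1. TBSOTf and Et3N at −78 °C then silylate the hydroxyl and convert the pyranone into the isolable bis-silyl dienol ether F2. A classical BF3·OEt2-mediated intramolecular Mukaiyama aldol closes the ring to the 7-silyl ether F3, whose diastereomers can be separated. HF·pyridine then gives 14.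

Step 11 is the second risk. The hemiacetal aluminate could collapse to the ring-opened aldehyde, which would be reduced further, or the alkyl esters could be attacked, and the acid chloride could be lost through ketene formation. The fallback sets out from 18 and returns at 21. The lactone is reduced with the electrophilic borane bis(3-methylbutan-2-yl)borane, which takes lactones to lactols in the presence of esters, and the lactol F4 is isolated and allowed to settle into its more stable C1 configuration. It is then acylated in a separate step with 19 and pyridine at −40 °C.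

Step 9 is the third risk. If the tertiary hydroxyl does not exchange onto boron, hydride may add to the wrong face of C7 or in the conjugate sense. The fallback sets out from 15 and returns at 16, replacing substrate direction by reagent control: a Corey–Bakshi–Shibata reduction with the oxazaborolidine enantiomer matched to the 7S carbinol and catecholborane. It makes no new compound.

**Further compounds**

F1 | step 7 | (3R)-4-[5-(acetoxymethyl)-2-oxo-2H-pyran-4-yl]-3-hydroxy-2-oxobutyl 3-methylbutanoate | CC(C)CC(=O)OCC(=O)[C@H](O)CC1=CC(=O)OC=C1COC(C)=O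
F2 | step 7 | (3R)-bis(tert-butyldimethylsilyl) dienol ether: 6-silyloxy-4H-pyran-4-ylidene with the side chain on the C9 side of the exocyclic C5=C6 bond, 3-silyloxy-2-oxobutyl 3-methylbutanoate chain | CC(C)CC(=O)OCC(=O)[C@H](O[Si](C)(C)C(C)(C)C)/C=C1\C=C(O[Si](C)(C)C(C)(C)C)OC=C1COC(C)=O
F3 | step 7 | (7R,8R,9S)-7-(tert-butyldimethylsilyloxy)-8-hydroxy lactone | CC(C)(C)[Si](C)(C)O[C@@H]1C=C2C(COC(C)=O)=COC(=O)[C@@H]2[C@@]1(O)COC(=O)CC(C)C
F4 | step 11 | (1R,7S,8R,9S)-1-hydroxy lactol of 18 | CC[C@H](C)CC(=O)O[C@H]1C=C2C(COC(C)=O)=CO[C@@H](O)[C@@H]2[C@@]1(O)COC(=O)CC(C)C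
F0 | step 9 | none | none
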